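## Retrosynthetic overview

- The (E)-propenal side chain is attached last, by Heck coupling of an aryl bromide with acrolein diethyl acetal; the same acid treatment frees the aldehyde and the guaiacyl phenol.
- The CH2OH group comes from a vinyl group (ozonolysis, NaBH4) on a trans-2-aryl-3-vinyl-1,4-benzodioxane.
- The dioxane ring is the only ring made (both benzene rings are bought). It is closed by intramolecular Cu-catalysed aryl C–O coupling of a syn β-aryloxy homoallylic alcohol onto an ortho-bromide, with retention at both stereocentres.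
- The C7'–C8' bond joins MOM-vanillin to a (Z)-γ-aryloxyallyl-B(Ipc)2 reagent, an α-aryloxyallyl anion equivalent whose nucleophilic carbon is the masked carbonyl carbon of acrolein. This one step sets C7', C8' and the C8'–O–aryl ether.
- The allylborane comes from an aryloxyallene (2,4-dibromo-6-methoxyphenol plus propargyl bromide) and (+)-Ipc2BH.

Assumption: 2,4-dibromo-6-methoxyphenol and (+)-Ipc2BH (from (−)-α-pinene) are bought. C7' is the carbon carrying the guaiacyl ring and C8' the carbon carrying CH2OH.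

## Route

Step 1
Reactants: 1 vanillin
Product: 2 3-methoxy-4-(methoxymethoxy)benzaldehyde
Conditions: NaH, MOMCl, THF–DMF, 0 °C → rt
Reagents that add atoms: chloromethyl methyl ether (MOMCl), COCCl
Why: Williamson-type O-alkylation of the phenoxide (MOM protection) masks the acidic phenol, which would otherwise protonate the allylborane in step 3 and compete in the Cu-catalysed etherification in step 4; no stereocentre is involved.

Step 2
Reactants: 3 2,4-dibromo-6-methoxyphenol; 4 propargyl bromide
Product: 6 1,5-dibromo-3-methoxy-2-(propa-1,2-dien-1-yloxy)benzene, via propargyl ether 5 (not isolated)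
Conditions: K2CO3, acetone, 50 °C; filter, evaporate; then KOtBu (0.3 equiv), THF, 0 °C → rt
Reagents that add atoms: none
Why: Williamson O-propargylation followed by base-catalysed propargyl-to-allenyl ether isomerisation (prototropic rearrangement), which stops at the aryloxyallene with catalytic KOtBu at room temperature; both ortho positions are blocked, so no Claisen pathway is open.

Step 3
Reactants: 6 1,5-dibromo-3-methoxy-2-(propa-1,2-dien-1-yloxy)benzene; 7 (+)-diisopinocampheylborane; 2 3-methoxy-4-(methoxymethoxy)benzaldehyde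
Product: 10 (1S,2S)-2-(2,4-dibromo-6-methoxyphenoxy)-1-[3-methoxy-4-(methoxymethoxy)phenyl]but-3-en-1-ol, via allylborane 8 (not isolated), via borinate 9 (not isolated)
Conditions: 7 (1.2 equiv), 6 (1.3 equiv), THF, −25 °C, 5 h; then 2 (1.0 equiv), −78 → −40 °C; then NaOH, H2O2, 0 °C → rt
Reagents that add atoms: none
Why: Proposed new method: kinetic hydroboration of the unsubstituted terminal C=C of the aryloxyallene by bulky Ipc2BH (B to CH2, H to the central carbon anti to OAr) should give the (Z)-γ-aryloxyallylborane 8, in which the former acrolein carbonyl carbon, normally an electrophile, is the nucleophilic allyl terminus that adds to the Re face of aldehyde 2 through a chair Zimmerman–Traxler transition state (Z-allyl gives syn, the (−)-α-pinene-derived Ipc groups give 1S,2S), the closest known chemistry being Brown-type (Z)-γ-alkoxyallyl-B(Ipc)2 additions and Ipc2BH hydroboration of silyl- and boryl-substituted allenes to γ-substituted allylboranes, and hydroboration instead of lithiation is what lets both aryl bromides survive.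

Step 4
Reactants: 10 (1S,2S)-2-(2,4-dibromo-6-methoxyphenoxy)-1-[3-methoxy-4-(methoxymethoxy)phenyl]but-3-en-1-ol
Product: 11 (2S,3S)-7-bromo-3-ethenyl-5-methoxy-2-[3-methoxy-4-(methoxymethoxy)phenyl]-2,3-dihydro-1,4-benzodioxine
Conditions: CuI (10 mol %), 3,4,7,8-tetramethyl-1,10-phenanthroline (20 mol %), Cs2CO3, toluene (0.05 M), 110 °C
Reagents that add atoms: none
Why: Intramolecular Ullmann-type Cu-catalysed C(aryl)–O coupling, in which the copper alkoxide inserts into the neighbouring ortho C–Br and closes the six-membered ring (the para-bromide cannot cyclise and is kept); only the O–H bond reacts, so both stereocentres are retained and the syn alcohol gives the trans-(2S,3S) benzodioxane.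

Step 5
Reactants: 11 (2S,3S)-7-bromo-3-ethenyl-5-methoxy-2-[3-methoxy-4-(methoxymethoxy)phenyl]-2,3-dihydro-1,4-benzodioxine
Product: 14 [(2S,3S)-6-bromo-8-methoxy-3-[3-methoxy-4-(methoxymethoxy)phenyl]-2,3-dihydro-1,4-benzodioxin-2-yl]methanol, via ozonide 12 (not isolated), via aldehyde 13 (not isolated)
Conditions: O3, CH2Cl2, −78 °C (indicator dye end point); N2 purge; then NaBH4, MeOH, −78 → 0 °C
Reagents that add atoms: ozone, [O-][O+]=O
Why: Ozonolysis of the monosubstituted alkene, which reacts with ozone much faster than the arenes at −78 °C, and in situ NaBH4 reduction of the ozonide through the aldehyde to the primary alcohol; immediate cold reduction keeps the α-aryloxy aldehyde from epimerising at C8'.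

Step 6
Reactants: 14 [(2S,3S)-6-bromo-8-methoxy-3-[3-methoxy-4-(methoxymethoxy)phenyl]-2,3-dihydro-1,4-benzodioxin-2-yl]methanol; 15 acrolein diethyl acetal
Product: 18 (7'S,8'S)-nocomtal, via diethyl acetal 16 (not isolated), via MOM enal 17 (not isolated)
Conditions: Pd(OAc)2 (5 mol %), nBu4NOAc, K2CO3, KCl, DMF, 90 °C; aqueous work-up; then 3 M HCl, THF, 40 °C
Reagents that add atoms: water, O
Why: Mizoroki–Heck arylation of acrolein diethyl acetal at its terminal carbon with β-hydride elimination toward the benzylic side gives the (E)-cinnamyl acetal, and aqueous acid then hydrolyses both acetals (diethyl acetal to the enal, MOM ether to the phenol) without breaking a bond to either stereocentre.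

## Compound list

1 | vanillin | COc1cc(C=O)ccc1O | starting material
2 | 3-methoxy-4-(methoxymethoxy)benzaldehyde | COCOc1ccc(C=O)cc1OC | intermediate
3 | 2,4-dibromo-6-methoxyphenol | COc1cc(Br)cc(Br)c1O | starting material
4 | propargyl bromide | C#CCBr | starting material
5 | 1,5-dibromo-3-methoxy-2-(prop-2-yn-1-yloxy)benzene | COc1cc(Br)cc(Br)c1OCC#C | intermediate (not isolated)
6 | 1,5-dibromo-3-methoxy-2-(propa-1,2-dien-1-yloxy)benzene | COc1cc(Br)cc(Br)c1OC=C=C | intermediate
7 | (+)-diisopinocampheylborane, bis[(1S,2R,3S,5S)-2,6,6-trimethylbicyclo[3.1.1]hept-3-yl]borane, from (−)-α-pinene | [H]B([C@H]1C[C@H]2C[C@@H]([C@@H]1C)C2(C)C)[C@H]1C[C@H]2C[C@@H]([C@@H]1C)C2(C)C | starting material (chiral reagent)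
8 | [(2Z)-3-(2,4-dibromo-6-methoxyphenoxy)prop-2-en-1-yl]diisopinocampheylborane | COc1cc(Br)cc(Br)c1O/C=C\CB([C@H]1C[C@H]2C[C@@H]([C@@H]1C)C2(C)C)[C@H]1C[C@H]2C[C@@H]([C@@H]1C)C2(C)C | intermediate (not isolated)
9 | (1S,2S)-2-(2,4-dibromo-6-methoxyphenoxy)-1-[3-methoxy-4-(methoxymethoxy)phenyl]but-3-en-1-yl diisopinocampheylborinate | B(O[C@@H](c1ccc(OCOC)c(OC)c1)[C@H](C=C)Oc1c(Br)cc(Br)cc1OC)([C@H]1C[C@H]2C[C@@H]([C@@H]1C)C2(C)C)[C@H]1C[C@H]2C[C@@H]([C@@H]1C)C2(C)C | intermediate (not isolated)
10 | (1S,2S)-2-(2,4-dibromo-6-methoxyphenoxy)-1-[3-methoxy-4-(methoxymethoxy)phenyl]but-3-en-1-ol (syn) | O[C@@H](c1ccc(OCOC)c(OC)c1)[C@H](C=C)Oc1c(Br)cc(Br)cc1OC | intermediate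
11 | (2S,3S)-7-bromo-3-ethenyl-5-methoxy-2-[3-methoxy-4-(methoxymethoxy)phenyl]-2,3-dihydro-1,4-benzodioxine (trans) | COCOc1ccc([C@@H]2Oc3cc(Br)cc(OC)c3O[C@H]2C=C)cc1OC | intermediate
12 | 3-[(2R,3S)-6-bromo-8-methoxy-3-[3-methoxy-4-(methoxymethoxy)phenyl]-2,3-dihydro-1,4-benzodioxin-2-yl]-1,2,4-trioxolane (both epimers at the trioxolane carbon) | COCOc1ccc([C@@H]2Oc3cc(Br)cc(OC)c3O[C@H]2C4OCOO4)cc1OC | intermediate (not isolated)
13 | (2R,3S)-6-bromo-8-methoxy-3-[3-methoxy-4-(methoxymethoxy)phenyl]-2,3-dihydro-1,4-benzodioxine-2-carbaldehyde (same spatial arrangement as 11; descriptor changes by priority only) | COCOc1ccc([C@@H]2Oc3cc(Br)cc(OC)c3O[C@H]2C=O)cc1OC | intermediate (not isolated)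
14 | [(2S,3S)-6-bromo-8-methoxy-3-[3-methoxy-4-(methoxymethoxy)phenyl]-2,3-dihydro-1,4-benzodioxin-2-yl]methanol | COCOc1ccc([C@@H]2Oc3cc(Br)cc(OC)c3O[C@H]2CO)cc1OC | intermediate
15 | acrolein diethyl acetal (3,3-diethoxyprop-1-ene) | C=CC(OCC)OCC | starting material
16 | [(2S,3S)-6-[(1E)-3,3-diethoxyprop-1-en-1-yl]-8-methoxy-3-[3-methoxy-4-(methoxymethoxy)phenyl]-2,3-dihydro-1,4-benzodioxin-2-yl]methanol | COCOc1ccc([C@@H]2Oc3cc(/C=C/C(OCC)OCC)cc(OC)c3O[C@H]2CO)cc1OC | intermediate (not isolated)
17 | (2E)-3-[(2S,3S)-2-(hydroxymethyl)-8-methoxy-3-[3-methoxy-4-(methoxymethoxy)phenyl]-2,3-dihydro-1,4-benzodioxin-6-yl]prop-2-enal | COCOc1ccc([C@@H]2Oc3cc(/C=C/C=O)cc(OC)c3O[C@H]2CO)cc1OC | intermediate (not isolated)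
18 | (7'S,8'S)-nocomtal, (2E)-3-[(2S,3S)-3-(4-hydroxy-3-methoxyphenyl)-2-(hydroxymethyl)-8-methoxy-2,3-dihydro-1,4-benzodioxin-6-yl]prop-2-enal | COc1cc([C@@H]2Oc3cc(/C=C/C=O)cc(OC)c3O[C@H]2CO)ccc1O | target

## Summary

Total step count: 6. Longest linear sequence: 5 steps (3 → 6 → 10 → 11 → 14 → 18; step 1 is a one-step branch).

Three steps most likely to fail, each with a fallback:

Step 3 (key step). The risks are hydroboration at the enol-ether C=C instead of the terminal C=C, and Z/E scrambling or 1,2-migration of the allyldialkylborane above about −25 °C. The fallback sets out from allene 6 and comes back at 10. Platinum(0)-catalysed hydroboration of 6 with pinacolborane (Pt(dba)2, bulky phosphine, toluene, rt) gives the isolable, configurationally stable 2-[(2Z)-3-(2,4-dibromo-6-methoxyphenoxy)prop-2-en-1-yl]-4,4,5,5-tetramethyl-1,3,2-dioxaborolane F1. This boronate is then added to aldehyde 2 under chiral phosphoric acid catalysis ((R)-TRIP, 5 mol %, toluene, −30 °C, the enantiomer chosen to deliver Re-face attack). The same closed transition state gives the syn product, and hydrolytic work-up gives 10.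

Step 4. The Cu-catalysed closure on a hindered secondary benzylic alkoxide may be slow, and alkoxide-driven loss of aryloxide or oligomerisation at the para-bromide may compete. The fallback sets out from 10 and comes back at 11, and moves the ring closure from the aryl carbon to the benzylic carbon. Deprotonation and alkoxide/ether-directed Br/Mg exchange at the ortho-bromide (iPrMgCl, then iPrMgCl·LiCl, THF, −20 → 0 °C), then B(OMe)3 and NaBO3 oxidation, give (1S,2S)-2-(4-bromo-2-hydroxy-6-methoxyphenoxy)-1-[3-methoxy-4-(methoxymethoxy)phenyl]but-3-en-1-ol F2. Catalytic BF3·OEt2 in CH2Cl2 at −40 °C ionises the p-alkoxybenzylic alcohol, and capture by the phenol gives the thermodynamically preferred trans-benzodioxane 11. C8' is untouched and C7' is set by the trans preference.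

Step 6. The electron-rich aryl bromide may couple sluggishly under ligand-free Heck conditions, or β-hydride elimination may go toward the acetal and give the propanoate ester. The fallback sets out from 14 and comes back at 17. Suzuki–Miyaura vinylation (potassium vinyltrifluoroborate, PdCl2(dppf), Cs2CO3, THF–H2O, 80 °C) gives [(2S,3S)-6-ethenyl-8-methoxy-3-[3-methoxy-4-(methoxymethoxy)phenyl]-2,3-dihydro-1,4-benzodioxin-2-yl]methanol F3. Olefin cross-metathesis with crotonaldehyde (Hoveyda–Grubbs II, CH2Cl2, 40 °C) then gives the (E)-enal 17, which is hydrolysed to 18 with 3 M HCl/THF as in step 6.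

Further compounds
F1 | step 3 | 2-[(2Z)-3-(2,4-dibromo-6-methoxyphenoxy)prop-2-en-1-yl]-4,4,5,5-tetramethyl-1,3,2-dioxaborolane | COc1cc(Br)cc(Br)c1O/C=C\CB1OC(C)(C)C(C)(C)O1
F2 | step 4 | (1S,2S)-2-(4-bromo-2-hydroxy-6-methoxyphenoxy)-1-[3-methoxy-4-(methoxymethoxy)phenyl]but-3-en-1-ol | O[C@@H](c1ccc(OCOC)c(OC)c1)[C@H](C=C)Oc1c(O)cc(Br)cc1OC
F3 | step 6 | [(2S,3S)-6-ethenyl-8-methoxy-3-[3-methoxy-4-(methoxymethoxy)phenyl]-2,3-dihydro-1,4-benzodioxin-2-yl]methanol | COCOc1ccc([C@@H]2Oc3cc(C=C)cc(OC)c3O[C@H]2CO)cc1OC
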